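The data are calculated for an exercise; noise was put on by code.

The question is what stands in the flask at 40 min, so I follow G's fall and draw the rest of the curve around it.

| flask | G | L | remark | time |
|---|---|---|---|---|
| birch | 0.17 M | 0.237 M (in portions, 4) | run made earlier; portions every 6.0 min |  |
| elm | 0.38 M | 0.237 M (in portions, 4) | run made earlier; portions every 6.0 min |  |
| larch | 0.25 M | 0.12 M (in portions, 4) | run made earlier; portions every 6.0 min |  |
| flask | 0.25 M | 0.237 M (in portions, 4) | the portions of L follow each other after 6.0 min, the first at the start | 40 min |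

- birch (time / min: X / %, G / %): 2.50: 10.5, 79.0; 8.00: 26.0, 47.4; 15.0: 33.7, 22.8; 20.0: 36.6, 14.6; 30.0: 35.9, 4.3; 40.0: 36.1, 0.9; 50.0: 36.0, 0
- elm (time / min: X / %, G / %): 4.00: 9.9, 69.7; 6.00: 10.2, 60.3; 8.00: 18.8, 50.6; 15.0: 24.6, 28.5; 20.0: 28.0, 19.1; 30.0: 29.9, 7.2; 50.0: 29.1, 1.1
- larch (time / min: X / %, G / %): 4.00: 7.7, 71.2; 12.0: 14.6, 38.5; 20.0: 22.8, 20.3; 30.0: 23.6, 8.3; 50.0: 23.3, 3.0

(readings scatter by 0.5 percentage points)

* the X in the flask at 40 min, as a percentage of the G charged
* the G in the flask at 40 min, as a percentage of the G charged
* concentration of L at 40 min, in M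

- the numbers in the tables scatter by 0.5 percentage points (one standard deviation)

1. Birch and elm carry this flask's L charge, 0.237 M, and a first-order fall through their G readings at 30.0 min halves G every 6.61 min in birch and every 7.90 min in elm.

2. This flask's G charge lies 38.1% of the way from birch to elm, so I take for it a G half-life, the time in which a pseudo-first-order fall halves G, of 7.10 min.

3. Larch, with this flask's G charge but 0.12 M of L, reads a longer one, 8.35 min, so at this G charge I take the G half-life to shorten as the L charge grows.

4. So I put G's first fall in this flask at 0.0976 min⁻¹ of what is there, and I expect X to climb in steps, as the stall in the elm readings from 9.9% to 10.2% between 4.00 min and 6.00 min suggests.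

5. X reads level at 36.0% in birch and 29.5% in elm, so by the same share I let this flask's X run into 33.5%, and I put G at that height at 11.2 min.

6. I expect the knee in X just after the last portion at 18.0 min, when I put G at 17.3%.

7. At 40 min I put G at 2.01%, and I give no figure for L, since no table has a column for it.

8. The forecast, reckoned its own way, gives 33% X, 1.9% G and 0 M L, in its words “L is essentially zero”.

9. The flask gives 34.5% X, 2.05% G and 0.0479 M L.

    G ⇌ Z (K = 1.78, k = 0.0835 min⁻¹)
    G + L → Q (k = 0.343 M⁻¹ min⁻¹)
    L + Z → X (k = 30.9 M⁻¹ min⁻¹)
    Z → D (k = 0.319 min⁻¹)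
    X ⇌ J (K = 0.860, k = 0.0766 min⁻¹)

Taken as one first-order fall over the whole run, the flask's G gives a half-life of 7.13 min against my 7.10 min, and the relaxation half-life of G and Z by the step between them alone, both ways together, 5.32 min, is shorter than the 40 min of the run. For the neighbour flask with 0.40 M of L, the line through the larch half-life and my half-life for this flask gives a G half-life of 5.36 min and so G at 0.567%, and that neighbour flask holds 0.549% of G at 40 min.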